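**Retrosynthetic overview**

1. Feature: ring A (C1, C14, C13, C12, C11, C15) holds the quaternary C15 between C1 and C11 and the exocyclic C12=C18 olefin beside the C13 ketone. A C15 radical on C1 that closes on C11 of a C11=C12 olefin in a fourteen-membered ring (C1–C14) and then loses a C18 hydrogen leaves exactly this pattern, and the same bond cuts out the twelve-membered ring (C1–C11, C15).
2. Endgame, read backwards: the C13 ketone comes from allylic oxidation (SeO2, then Dess–Martin) of the C12=C18 olefin; the two trans (R,R)-oxiranes come from Shi epoxidation of C3=C4 and C7=C8 of (10S)-10-acetoxyverticilla-3,7,12(18)-triene.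
3. Key disconnection C11–C15 (transannular hydrogen-atom-transfer cycloisomerization) leads back to (1S,10S)-10-acetoxycembra-3,7,11,15-tetraene.
4. Fourteen-membered ring: C10–C11 by CrCl2/NiCl2 closure of an (E)-vinyl iodide onto an aldehyde, with C10 then fixed by oxidation and CBS reduction; C5–C6 by allylic sulfone alkylation and desulfonylation; C3=C4 by Wittig olefination; C11=C12 and C7=C8 by alkyne carboalumination.
5. (S)-Limonene supplies C1 with its isopropenyl group (C15–C17), C2, C3 and C11–C14. Ring order: fourteen-membered ring first, then ring A together with the twelve-membered ring, then the two oxiranes.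

Key step: step 19

Remark: verticillane numbering is used for all intermediates (C18 on C12, C19 on C4, C20 on C8, acetoxy on C10); because a five-carbon prenyl unit would leave the chain one carbon (C10) short, C6–C10 with C20 is brought in as a six-carbon allylic sulfone.

**Route**

Step 1
Reactants: 1 (S)-limonene
Product: 4 (5S)-7,7-dimethoxy-5-(prop-1-en-2-yl)heptan-2-one, via hydroperoxy aldehyde 2 (not isolated), via hydroperoxy acetal 3 (not isolated)
Conditions: O3 (1.0 equiv, Sudan Red 7B end point), CH2Cl2/MeOH, −78 °C; TsOH·H2O (cat.), rt; NaHCO3; Me2S, rt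
Reagents that add atoms: ozone, [O-][O+]=O; methanol, CO
Why: Unsymmetrical ozonolysis in methanol, in which ozone should consume the electron-rich trisubstituted ring olefin before the 1,1-disubstituted one, the aldehyde end is acetalized and the methoxy hydroperoxide end is reduced to the methyl ketone, with the limonene stereocenter (later C1) untouched.

Step 2
Reactants: 4 (5S)-7,7-dimethoxy-5-(prop-1-en-2-yl)heptan-2-one
Product: 7 [(5S)-7,7-dimethoxy-5-(prop-1-en-2-yl)hept-1-yn-1-yl]trimethylsilane, via enol phosphate 5 (not isolated), via lithium acetylide 6 (not isolated)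
Conditions: LDA (1.1 equiv), THF, −78 °C; ClP(O)(OEt)2, −78 °C → rt; LDA (2.3 equiv), −78 °C → rt; TMSCl, −78 °C → rt
Reagents that add atoms: chlorotrimethylsilane, C[Si](C)(C)Cl; diethyl chlorophosphate, CCOP(=O)(Cl)OCC (its atoms stay only in 5); lithium diisopropylamide, [Li]N(C(C)C)C(C)C (lithium only in 6)
Why: Methyl ketone to alkyne conversion through the kinetic enol phosphate and double elimination (Negishi protocol), with C-silylation of the acetylide in the same flask so that the alkyne is inert in the later hydride step.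

Step 3
Reactants: 7 [(5S)-7,7-dimethoxy-5-(prop-1-en-2-yl)hept-1-yn-1-yl]trimethylsilane
Product: 8 (3S)-3-(prop-1-en-2-yl)-7-(trimethylsilyl)hept-6-ynal
Conditions: TsOH·H2O (cat.), acetone/H2O, rt
Reagents that add atoms: water, O
Why: Acid-catalysed acetal hydrolysis, which the silylalkyne and the isopropenyl group should tolerate, and the stereocenter is β to the aldehyde and cannot epimerize.

Step 4
Reactants: 8 (3S)-3-(prop-1-en-2-yl)-7-(trimethylsilyl)hept-6-ynal; 9 ethyl 2-(triphenylphosphoranylidene)propanoate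
Product: 10 ethyl (2E,5S)-2-methyl-5-(prop-1-en-2-yl)-9-(trimethylsilyl)non-2-en-8-ynoate
Conditions: CH2Cl2, rt → 40 °C
Reagents that add atoms: none
Why: Wittig olefination with a stabilized α-methyl ylide, which should give the (E)-trisubstituted enoate (C3=C4 with C19).

Step 5
Reactants: 10 ethyl (2E,5S)-2-methyl-5-(prop-1-en-2-yl)-9-(trimethylsilyl)non-2-en-8-ynoate
Product: 11 (2E,5S)-2-methyl-5-(prop-1-en-2-yl)-9-(trimethylsilyl)non-2-en-8-yn-1-ol
Conditions: DIBAL-H, CH2Cl2, −78 °C; Rochelle salt work-up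
Reagents that add atoms: none
Why: 1,2-Reduction of the enoate by DIBAL-H to the (E)-allylic alcohol, with the silylalkyne and the isolated olefin inert at low temperature.

Step 6
Reactants: 11 (2E,5S)-2-methyl-5-(prop-1-en-2-yl)-9-(trimethylsilyl)non-2-en-8-yn-1-ol
Product: 12 (2E,5S)-1-bromo-2-methyl-5-(prop-1-en-2-yl)-9-(trimethylsilyl)non-2-en-8-yne
Conditions: CBr4, PPh3, CH2Cl2, 0 °C
Reagents that add atoms: carbon tetrabromide, BrC(Br)(Br)Br
Why: Appel bromination of a primary allylic alcohol, which proceeds by SN2 displacement without allylic transposition or loss of olefin geometry.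

Step 7
Reactants: 13 tert-butyl(but-3-yn-1-yloxy)dimethylsilane
Product: 16 (2E)-5-{[tert-butyl(dimethyl)silyl]oxy}-3-methylpent-2-en-1-ol, via alkenylalane 14 (not isolated), via lithium alanate 15 (not isolated)
Conditions: Me3Al, Cp2ZrCl2 (20 mol%), CH2Cl2, 0 °C → rt; n-BuLi, THF/hexane, −78 → 0 °C; (CH2O)n, rt
Reagents that add atoms: trimethylaluminium, C[Al](C)C; formaldehyde (as paraformaldehyde), C=O; n-butyllithium, [Li]CCCC (butyl and lithium only in 15)
Why: Negishi zirconium-catalysed carboalumination adds methyl (C20) and aluminium syn across the alkyne, which fixes the E geometry of C7=C8, and the derived alanate adds to formaldehyde with retention to give C6.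

Step 8
Reactants: 16 (2E)-5-{[tert-butyl(dimethyl)silyl]oxy}-3-methylpent-2-en-1-ol
Product: 17 {[(3E)-5-bromo-3-methylpent-3-en-1-yl]oxy}(tert-butyl)dimethylsilane
Conditions: CBr4, PPh3, CH2Cl2, 0 °C
Reagents that add atoms: carbon tetrabromide, BrC(Br)(Br)Br
Why: Appel bromination of the primary allylic alcohol under neutral conditions that keep the silyl ether.

Step 9
Reactants: 17 {[(3E)-5-bromo-3-methylpent-3-en-1-yl]oxy}(tert-butyl)dimethylsilane; 18 sodium benzenesulfinate
Product: 19 tert-butyl(dimethyl){[(3E)-3-methyl-5-(phenylsulfonyl)pent-3-en-1-yl]oxy}silane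
Conditions: DMF, rt
Reagents that add atoms: none
Why: SN2 S-alkylation of the sulfinate by the primary allylic bromide gives the allylic sulfone that will carry C6 as a carbanion.

Step 10
Reactants: 19 tert-butyl(dimethyl){[(3E)-3-methyl-5-(phenylsulfonyl)pent-3-en-1-yl]oxy}silane; 12 (2E,5S)-1-bromo-2-methyl-5-(prop-1-en-2-yl)-9-(trimethylsilyl)non-2-en-8-yne
Product: 21 tert-butyl(dimethyl){[(3E,7E,10S)-3,7-dimethyl-5-(phenylsulfonyl)-10-(prop-1-en-2-yl)-14-(trimethylsilyl)tetradeca-3,7-dien-13-yn-1-yl]oxy}silane as a mixture of C5 epimers, via lithiated sulfone 20 (not isolated)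
Conditions: n-BuLi, THF, −78 °C; then 12, −78 → −20 °C
Reagents that add atoms: n-butyllithium, [Li]CCCC (lithium only in 20)
Why: Alkylation of the α-sulfonyl allylic carbanion at its α-carbon by the allylic bromide (sulfone-based allyl–allyl coupling) forms C5–C6 with both olefin geometries intact, and the unselective sulfone-bearing center is removed in step 11.

Step 11
Reactants: 21 coupled sulfone (name as in step 10)
Product: 22 tert-butyl(dimethyl){[(3E,7E,10S)-3,7-dimethyl-10-(prop-1-en-2-yl)-14-(trimethylsilyl)tetradeca-3,7-dien-13-yn-1-yl]oxy}silane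
Conditions: Pd(dppp)Cl2 (5 mol%), LiBHEt3, THF, 0 °C
Reagents that add atoms: none
Why: Palladium-catalysed hydride desulfonylation, in which zerovalent palladium ionizes the allylic sulfone to a π-allyl complex and hydride goes to the less substituted terminus C6, so the C7=C8 olefin should stay in place and E.

Step 12
Reactants: 22 silyl ether/silylalkyne (name as in step 11)
Product: 23 (3E,7E,10S)-3,7-dimethyl-10-(prop-1-en-2-yl)tetradeca-3,7-dien-13-yn-1-ol
Conditions: TBAF, THF, rt
Reagents that add atoms: none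
Why: Fluoride-induced desilylation cleaves both the O–Si bond of the silyl ether and the C(sp)–Si bond of the silylalkyne in one operation.

Step 13
Reactants: 23 (3E,7E,10S)-3,7-dimethyl-10-(prop-1-en-2-yl)tetradeca-3,7-dien-13-yn-1-ol
Product: 25 (3E,7E,10S,13E)-14-iodo-3,7,13-trimethyl-10-(prop-1-en-2-yl)tetradeca-3,7,13-trien-1-ol, via alkenylalane 24 (not isolated)
Conditions: Me3Al, Cp2ZrCl2 (50 mol%), CH2Cl2, 0 °C → rt; I2, THF, −30 → 0 °C
Reagents that add atoms: trimethylaluminium, C[Al](C)C; iodine, II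
Why: Negishi carboalumination of the terminal alkyne (syn, methyl C18 to C12) followed by iodinolysis with retention should give the (E)-vinyl iodide, with the hydroxyl carried as its aluminium alkoxide and the olefins unreactive.

Step 14
Reactants: 25 (3E,7E,10S,13E)-14-iodo-3,7,13-trimethyl-10-(prop-1-en-2-yl)tetradeca-3,7,13-trien-1-ol
Product: 26 (3E,7E,10S,13E)-14-iodo-3,7,13-trimethyl-10-(prop-1-en-2-yl)tetradeca-3,7,13-trienal
Conditions: Dess–Martin periodinane, NaHCO3, CH2Cl2, 0 °C; used at once
Reagents that add atoms: none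
Why: Buffered Dess–Martin oxidation should give the β,γ-unsaturated aldehyde without migration of the C7=C8 olefin into conjugation.

Step 15
Reactants: 26 (3E,7E,10S,13E)-14-iodo-3,7,13-trimethyl-10-(prop-1-en-2-yl)tetradeca-3,7,13-trienal
Product: 27 (2E,6S,8E,12E)-3,9,13-trimethyl-6-(prop-1-en-2-yl)cyclotetradeca-2,8,12-trien-1-ol as a mixture of C1 epimers (cembra-3,7,11,15-tetraen-10-ol)
Conditions: CrCl2 (excess), NiCl2 (cat.), DMSO/THF, rt, syringe-pump addition, high dilution
Reagents that add atoms: none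
Why: Nozaki–Hiyama–Kishi reaction, in which zerovalent nickel inserts into the C–I bond and the alkenyl group passes to trivalent chromium and adds to the aldehyde, closing the fourteen-membered ring at C10–C11 with retention of the E olefin, while C10 forms unselectively and is corrected in steps 16 and 17.

Step 16
Reactants: 27 macrocyclic allylic alcohol (C10 epimers)
Product: 28 (2E,6S,8E,12E)-3,9,13-trimethyl-6-(prop-1-en-2-yl)cyclotetradeca-2,8,12-trien-1-one
Conditions: Dess–Martin periodinane, NaHCO3, CH2Cl2, 0 °C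
Reagents that add atoms: none
Why: Dess–Martin oxidation of the allylic alcohol converges both C10 epimers on one enone under non-basic conditions that leave the skipped C7=C8 olefin in place.

Step 17
Reactants: 28 (2E,6S,8E,12E)-3,9,13-trimethyl-6-(prop-1-en-2-yl)cyclotetradeca-2,8,12-trien-1-one
Product: 29 (1S,2E,6S,8E,12E)-3,9,13-trimethyl-6-(prop-1-en-2-yl)cyclotetradeca-2,8,12-trien-1-ol [(1S,10S)-cembra-3,7,11,15-tetraen-10-ol]
Conditions: (R)-Me-CBS oxazaborolidine [(R)-1-methyl-3,3-diphenyltetrahydro-1H,3H-pyrrolo[1,2-c][1,3,2]oxazaborole], catecholborane, toluene, −78 °C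
Reagents that add atoms: none
Why: Corey–Bakshi–Shibata reduction with the alkenyl group as the large substituent, so the (R)-oxazaborolidine should deliver hydride to the face that gives the (10S)-alcohol, and catecholborane does not hydroborate the olefins at this temperature.

Step 18
Reactants: 29 (1S,10S)-cembra-3,7,11,15-tetraen-10-ol
Product: 30 (1S,2E,6S,8E,12E)-3,9,13-trimethyl-6-(prop-1-en-2-yl)cyclotetradeca-2,8,12-trien-1-yl acetate [(1S,10S)-10-acetoxycembra-3,7,11,15-tetraene]
Conditions: Ac2O, DMAP (cat.), pyridine, CH2Cl2, 0 °C → rt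
Reagents that add atoms: acetic anhydride, CC(=O)OC(C)=O
Why: DMAP-catalysed acylation of the secondary allylic alcohol with retention at C10.

Step 19
Reactants: 30 (1S,10S)-10-acetoxycembra-3,7,11,15-tetraene
Product: 31 (1S,10S,11R)-10-acetoxyverticilla-3E,7E,12(18)-triene (C2 and C10 trans on ring A)
Conditions: Co(salen)Cl (5 mol%; salen = N,N′-bis(3,5-di-tert-butylsalicylidene)cyclohexane-1,2-diamine dianion), PhSiH3 (5 mol%), degassed benzene, rt, stopped at full conversion of 30
Reagents that add atoms: none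
Why: Proposed new method: the trivalent cobalt chloride complex and PhSiH3 should form a cobalt hydride that transfers a hydrogen atom to C16 of the isopropenyl group, the only 1,1-disubstituted olefin, which leaves the three trisubstituted ring olefins untouched and gives the tertiary C15 radical beside divalent cobalt; the closest known reaction types are the cobalt-hydride hydrogen-atom-transfer cycloisomerization of acyclic dienes and the Cp2TiCl-mediated 6-endo radical cyclization that ends in an exocyclic olefin, neither of which has been run across a macrocycle. The C15 radical should close ring A in 6-endo-trig mode at C11, because the 5-exo alternative at C12 would join two fully substituted carbons, and this one bond also divides the fourteen-membered ring into ring A and the twelve-membered ring. Divalent cobalt should then take a hydrogen atom from C18, the least hindered β-position of the tertiary C12 radical, which gives the exocyclic C12=C18 olefin and returns the hydride, so the step is a redox-neutral isomerization with catalytic silane. The new stereocenter C11 is set by the conformation of the E,E,E ring: with C10–H eclipsing the C11=C12 bond (least A(1,3) strain against C18), the required face of C11 is the one anti to the C10–C9 ring bond, which gives an antiperiplanar C15–C11–C10–C9 unit in the new twelve-membered ring and leaves C1–C2 and C11–C10 trans on ring A as in the enzymatic closure, but this face also carries the acetoxy group and the outcome is not secured. The step needs chemoselective hydrogen-atom transfer (secured by the single unhindered isopropenyl group), ring closure faster than loss of the hindered tertiary C1–H (the only other β-hydrogen of the C15 radical apart from its own methyl groups), and a stop before the catalyst moves the new olefin into the ring (low loading; the product olefin is flanked by the tertiary C11 and is the more hindered one).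

Step 20
Reactants: 31 (1S,10S,11R)-10-acetoxyverticilla-3E,7E,12(18)-triene
Product: 32 (1S,3R,4R,7R,8R,10S,11R)-10-acetoxy-3,4:7,8-diepoxyverticill-12(18)-ene
Conditions: D-fructose-derived Shi ketone (1,2:4,5-di-O-isopropylidene-β-D-erythro-2,3-hexodiulo-2,6-pyranose), Oxone (KHSO5), K2CO3, Bu4NHSO4, MeCN/dimethoxymethane/aq. Na2B4O7 buffer (pH 10.5), 0 °C
Reagents that add atoms: potassium peroxymonosulfate, [K+].[O-]S(=O)(=O)OO
Why: Shi asymmetric epoxidation, in which the dioxirane of the D-fructose-derived ketone reacts through a spiro transition state with (E)-trisubstituted olefins to give (R,R)-oxiranes at C3/C4 and C7/C8, and as an electrophile it should prefer these two olefins over the hindered 1,1-disubstituted C12=C18.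

Step 21
Reactants: 32 (1S,3R,4R,7R,8R,10S,11R)-10-acetoxy-3,4:7,8-diepoxyverticill-12(18)-ene
Product: 33 10-acetoxy-3,4:7,8-diepoxyverticill-12(18)-en-13-ol as a mixture of C13 epimers (other centers as in 32)
Conditions: SeO2 (0.5 equiv), t-BuOOH, CH2Cl2, rt
Reagents that add atoms: tert-butyl hydroperoxide, CC(C)(C)OO; selenium dioxide (oxygen carrier), O=[Se]=O
Why: Selenium dioxide allylic oxidation (ene reaction at C18, then [2,3]-sigmatropic shift) should oxidize the allylic CH2 at C13 in preference to the hindered methine C11 and return the olefin to C12=C18, and the C13 configuration does not matter.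

Step 22
Reactants: 33 allylic alcohol (C13 epimers)
Product: 34 target CNP0339728.2, (1R,3R,4R,7R,8R,10S,11S)-10-acetoxy-3,4:7,8-diepoxyverticill-12(18)-en-13-one
Conditions: Dess–Martin periodinane, NaHCO3, CH2Cl2, 0 °C → rt
Reagents that add atoms: none
Why: Dess–Martin oxidation of the allylic alcohol to the α-methylene ketone under buffered, non-basic conditions that spare the oxiranes and the acetate.

**Compound list**

1 | (S)-limonene | CC1=CC[C@@H](C(C)=C)CC1 | starting material
2 | (3S)-6-hydroperoxy-6-methoxy-3-(prop-1-en-2-yl)heptanal (C6 epimers) | COC(C)(OO)CC[C@H](C(C)=C)CC=O | intermediate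
3 | (5S)-2-hydroperoxy-2,7,7-trimethoxy-5-(prop-1-en-2-yl)heptane (C2 epimers) | COC(C)(OO)CC[C@H](C(C)=C)CC(OC)OC | intermediate
4 | (5S)-7,7-dimethoxy-5-(prop-1-en-2-yl)heptan-2-one | CC(=O)CC[C@H](C(C)=C)CC(OC)OC | intermediate
5 | diethyl (5S)-7,7-dimethoxy-5-(prop-1-en-2-yl)hept-1-en-2-yl phosphate | C=C(OP(=O)(OCC)OCC)CC[C@H](C(C)=C)CC(OC)OC | intermediate
6 | [(5S)-7,7-dimethoxy-5-(prop-1-en-2-yl)hept-1-yn-1-yl]lithium | [Li]C#CCC[C@H](C(C)=C)CC(OC)OC | intermediate
7 | [(5S)-7,7-dimethoxy-5-(prop-1-en-2-yl)hept-1-yn-1-yl]trimethylsilane | C[Si](C)(C)C#CCC[C@H](C(C)=C)CC(OC)OC | intermediate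
8 | (3S)-3-(prop-1-en-2-yl)-7-(trimethylsilyl)hept-6-ynal | C[Si](C)(C)C#CCC[C@H](C(C)=C)CC=O | intermediate
9 | ethyl 2-(triphenylphosphoranylidene)propanoate | CCOC(=O)C(C)=P(c1ccccc1)(c1ccccc1)c1ccccc1 | starting material
10 | ethyl (2E,5S)-2-methyl-5-(prop-1-en-2-yl)-9-(trimethylsilyl)non-2-en-8-ynoate | CCOC(=O)/C(C)=C/C[C@@H](C(C)=C)CCC#C[Si](C)(C)C | intermediate
11 | (2E,5S)-2-methyl-5-(prop-1-en-2-yl)-9-(trimethylsilyl)non-2-en-8-yn-1-ol | OC/C(C)=C/C[C@@H](C(C)=C)CCC#C[Si](C)(C)C | intermediate
12 | (2E,5S)-1-bromo-2-methyl-5-(prop-1-en-2-yl)-9-(trimethylsilyl)non-2-en-8-yne | BrC/C(C)=C/C[C@@H](C(C)=C)CCC#C[Si](C)(C)C | intermediate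
13 | tert-butyl(but-3-yn-1-yloxy)dimethylsilane | C#CCCO[Si](C)(C)C(C)(C)C | starting material
14 | [(1E)-4-{[tert-butyl(dimethyl)silyl]oxy}-2-methylbut-1-en-1-yl]dimethylaluminium | C[Al](C)/C=C(\C)CCO[Si](C)(C)C(C)(C)C | intermediate
15 | lithium butyl[(1E)-4-{[tert-butyl(dimethyl)silyl]oxy}-2-methylbut-1-en-1-yl]dimethylaluminate | [Li+].CCCC[Al-](C)(C)/C=C(\C)CCO[Si](C)(C)C(C)(C)C | intermediate
16 | (2E)-5-{[tert-butyl(dimethyl)silyl]oxy}-3-methylpent-2-en-1-ol | OC/C=C(\C)CCO[Si](C)(C)C(C)(C)C | intermediate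
17 | {[(3E)-5-bromo-3-methylpent-3-en-1-yl]oxy}(tert-butyl)dimethylsilane | BrC/C=C(\C)CCO[Si](C)(C)C(C)(C)C | intermediate
18 | sodium benzenesulfinate | [Na+].[O-]S(=O)c1ccccc1 | starting material
19 | tert-butyl(dimethyl){[(3E)-3-methyl-5-(phenylsulfonyl)pent-3-en-1-yl]oxy}silane | O=S(=O)(C/C=C(\C)CCO[Si](C)(C)C(C)(C)C)c1ccccc1 | intermediate
20 | α-lithio derivative of sulfone 19 (lithium on the carbon bearing sulfur) | [Li]C(/C=C(\C)CCO[Si](C)(C)C(C)(C)C)S(=O)(=O)c1ccccc1 | intermediate
21 | tert-butyl(dimethyl){[(3E,7E,10S)-3,7-dimethyl-5-(phenylsulfonyl)-10-(prop-1-en-2-yl)-14-(trimethylsilyl)tetradeca-3,7-dien-13-yn-1-yl]oxy}silane (C5 epimers) | C[Si](C)(C)C#CCC[C@H](C(C)=C)C/C=C(\C)CC(S(=O)(=O)c1ccccc1)/C=C(\C)CCO[Si](C)(C)C(C)(C)C | intermediate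
22 | tert-butyl(dimethyl){[(3E,7E,10S)-3,7-dimethyl-10-(prop-1-en-2-yl)-14-(trimethylsilyl)tetradeca-3,7-dien-13-yn-1-yl]oxy}silane | C[Si](C)(C)C#CCC[C@H](C(C)=C)C/C=C(\C)CC/C=C(\C)CCO[Si](C)(C)C(C)(C)C | intermediate
23 | (3E,7E,10S)-3,7-dimethyl-10-(prop-1-en-2-yl)tetradeca-3,7-dien-13-yn-1-ol | C#CCC[C@H](C(C)=C)C/C=C(\C)CC/C=C(\C)CCO | intermediate
24 | (E)-alkenyldimethylalane of 23 with the hydroxyl as its dimethylaluminium alkoxide | C[Al](C)/C=C(\C)CC[C@H](C(C)=C)C/C=C(\C)CC/C=C(\C)CCO[Al](C)C | intermediate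
25 | (3E,7E,10S,13E)-14-iodo-3,7,13-trimethyl-10-(prop-1-en-2-yl)tetradeca-3,7,13-trien-1-ol | I/C=C(\C)CC[C@H](C(C)=C)C/C=C(\C)CC/C=C(\C)CCO | intermediate
26 | (3E,7E,10S,13E)-14-iodo-3,7,13-trimethyl-10-(prop-1-en-2-yl)tetradeca-3,7,13-trienal | I/C=C(\C)CC[C@H](C(C)=C)C/C=C(\C)CC/C=C(\C)CC=O | intermediate
27 | (2E,6S,8E,12E)-3,9,13-trimethyl-6-(prop-1-en-2-yl)cyclotetradeca-2,8,12-trien-1-ol, C1 epimers [(1S)-cembra-3,7,11,15-tetraen-10-ol, C10 epimers] | C=C(C)[C@@H]1C/C=C(\C)CC/C=C(\C)CC(O)/C=C(\C)CC1 | intermediate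
28 | (2E,6S,8E,12E)-3,9,13-trimethyl-6-(prop-1-en-2-yl)cyclotetradeca-2,8,12-trien-1-one | C=C(C)[C@@H]1C/C=C(\C)CC/C=C(\C)CC(=O)/C=C(\C)CC1 | intermediate
29 | (1S,2E,6S,8E,12E)-3,9,13-trimethyl-6-(prop-1-en-2-yl)cyclotetradeca-2,8,12-trien-1-ol [(1S,10S)-cembra-3,7,11,15-tetraen-10-ol] | C=C(C)[C@@H]1C/C=C(\C)CC/C=C(\C)C[C@H](O)/C=C(\C)CC1 | intermediate
30 | (1S,2E,6S,8E,12E)-3,9,13-trimethyl-6-(prop-1-en-2-yl)cyclotetradeca-2,8,12-trien-1-yl acetate [(1S,10S)-10-acetoxycembra-3,7,11,15-tetraene] | C=C(C)[C@@H]1C/C=C(\C)CC/C=C(\C)C[C@H](OC(C)=O)/C=C(\C)CC1 | intermediate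
31 | (1S,10S,11R)-10-acetoxyverticilla-3E,7E,12(18)-triene | C=C1CC[C@H]2C/C=C(\C)CC/C=C(\C)C[C@H](OC(C)=O)[C@H]1C2(C)C | intermediate
32 | (1S,3R,4R,7R,8R,10S,11R)-10-acetoxy-3,4:7,8-diepoxyverticill-12(18)-ene | C=C1CC[C@H]2C[C@H]3O[C@]3(C)CC[C@H]3O[C@]3(C)C[C@H](OC(C)=O)[C@H]1C2(C)C | intermediate
33 | 10-acetoxy-3,4:7,8-diepoxyverticill-12(18)-en-13-ol, C13 epimers, other centers as in 32 | C=C1C(O)C[C@H]2C[C@H]3O[C@]3(C)CC[C@H]3O[C@]3(C)C[C@H](OC(C)=O)[C@H]1C2(C)C | intermediate
34 | CNP0339728.2, (1R,3R,4R,7R,8R,10S,11S)-10-acetoxy-3,4:7,8-diepoxyverticill-12(18)-en-13-one | C=C1C(=O)C[C@H]2C[C@H]3O[C@]3(C)CC[C@H]3O[C@]3(C)C[C@H](OC(C)=O)[C@H]1C2(C)C | target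

**Step count and risks**

Total steps: 22. Longest linear sequence: 19 steps (steps 1–6 and 10–22); steps 7–9 make the sulfone fragment.

Most likely to fail:

1. Step 19 (proposed new method). The C15 radical may return a hydrogen atom through C1–H faster than it closes, which would give the isopropylidene isomer and erase the C1 stereocenter. It may also add to the wrong face of C11, or the catalyst may go on to move the new exocyclic olefin into ring A. The fallback forms the same bond by the polar, biomimetic path with known chemistry. It sets out from 30 and comes back at 31. Cobalt-catalysed Markovnikov hydrochlorination of the isopropenyl group (Co(BF4)2·6H2O with a salen-type ligand, PhSiH3, TsCl, t-BuOOH, EtOH; the trisubstituted olefins react far more slowly) should trap the C15 radical as the tertiary chloride (1S,10S)-10-acetoxy-15-chlorocembra-3E,7E,11E-triene F1. Halide abstraction with AgOTf and 2,6-di-tert-butyl-4-methylpyridine in CH2Cl2 at −78 °C should give the C15 cation without free acid. This cation should alkylate C11 in a transannular cation–olefin cyclization (Markovnikov, tertiary C12 cation) and lose a proton. The C12=C18 isomer 31 would be separated from the C12=C13 isomer on AgNO3-impregnated silica.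

2. Step 20. The conformation of the bicyclic triene may shield the required face of one or both ring olefins strongly enough to override the catalyst, and the dioxirane may also attack C12=C18. The fallback delivers each oxygen through a bromohydrin, which places it on the face opposite to the one an electrophile attacks. It sets out from 31 and comes back at 32. NBS in THF/H2O at 0 °C should give the bis-bromohydrin 10-acetoxy-3,7-dibromo-4,8-dihydroxyverticill-12(18)-ene F2 (bromine at the secondary and hydroxyl at the tertiary carbon of each former olefin, anti). K2CO3 in MeOH should close both oxiranes with inversion at C3 and C7 and cleave the acetate, giving 3,4:7,8-diepoxyverticill-12(18)-en-10-ol F3. Ac2O, DMAP and pyridine would return 32.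

3. Step 15. The C7=C8 double bond of aldehyde 26 may move into conjugation, and oligomers may form while the slow fourteen-membered closure competes. The fallback exchanges the roles of the two carbon–carbon bond formations: C10–C11 is made between two small fragments and the ring is closed at C5–C6 by intramolecular alkylation of the sulfone carbanion. It sets out from 19 and 11 and comes back at 27.
   - TBAF on 19 gives (3E)-3-methyl-5-(phenylsulfonyl)pent-3-en-1-ol F4, and buffered Dess–Martin oxidation gives (3E)-3-methyl-5-(phenylsulfonyl)pent-3-enal F5.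
   - K2CO3 in MeOH on 11 gives the terminal alkyne (2E,5S)-2-methyl-5-(prop-1-en-2-yl)non-2-en-8-yn-1-ol F6. Me3Al/Cp2ZrCl2 and then I2 give (2E,5S,8E)-9-iodo-2,8-dimethyl-5-(prop-1-en-2-yl)nona-2,8-dien-1-ol F7.
   - Intermolecular CrCl2/NiCl2 coupling of F7 with F5 in DMSO gives (2E,5S,8E,12E)-2,8,12-trimethyl-14-(phenylsulfonyl)-5-(prop-1-en-2-yl)tetradeca-2,8,12-triene-1,10-diol F8 (C10 epimers).
   - MsCl, LiCl and s-collidine in DMF at 0 °C convert only the primary allylic alcohol, giving the 1-chloro analogue of F8 with the 10-hydroxyl free, F9.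
   - LiHMDS (2.2 equiv) in THF at high dilution closes the ring to (1S)-6-(phenylsulfonyl)cembra-3E,7E,11E,15-tetraen-10-ol F10. Pd(dppp)Cl2/LiBHEt3 then removes the sulfone to give 27.

**Further compounds**

F1 | step 19 | (1S,10S)-10-acetoxy-15-chlorocembra-3E,7E,11E-triene | CC(C)(Cl)[C@@H]1C/C=C(\C)CC/C=C(\C)C[C@H](OC(C)=O)/C=C(\C)CC1
F2 | step 20 | 10-acetoxy-3,7-dibromo-4,8-dihydroxyverticill-12(18)-ene (Br/OH anti, configuration as drawn) | C=C1CC[C@H]2C[C@H](Br)[C@@](O)(C)CC[C@H](Br)[C@@](O)(C)C[C@H](OC(C)=O)[C@H]1C2(C)C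
F3 | step 20 | 3,4:7,8-diepoxyverticill-12(18)-en-10-ol (configuration of 32) | C=C1CC[C@H]2C[C@H]3O[C@]3(C)CC[C@H]3O[C@]3(C)C[C@H](O)[C@H]1C2(C)C
F4 | step 15 | (3E)-3-methyl-5-(phenylsulfonyl)pent-3-en-1-ol | O=S(=O)(C/C=C(\C)CCO)c1ccccc1
F5 | step 15 | (3E)-3-methyl-5-(phenylsulfonyl)pent-3-enal | O=S(=O)(C/C=C(\C)CC=O)c1ccccc1
F6 | step 15 | (2E,5S)-2-methyl-5-(prop-1-en-2-yl)non-2-en-8-yn-1-ol | OC/C(C)=C/C[C@@H](C(C)=C)CCC#C
F7 | step 15 | (2E,5S,8E)-9-iodo-2,8-dimethyl-5-(prop-1-en-2-yl)nona-2,8-dien-1-ol | OC/C(C)=C/C[C@@H](C(C)=C)CC/C(C)=C/I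
F8 | step 15 | (2E,5S,8E,12E)-2,8,12-trimethyl-14-(phenylsulfonyl)-5-(prop-1-en-2-yl)tetradeca-2,8,12-triene-1,10-diol (C10 epimers) | OC/C(C)=C/C[C@@H](C(C)=C)CC/C(C)=C/C(O)C/C(C)=C/CS(=O)(=O)c1ccccc1
F9 | step 15 | (2E,5S,8E,12E)-1-chloro-2,8,12-trimethyl-14-(phenylsulfonyl)-5-(prop-1-en-2-yl)tetradeca-2,8,12-trien-10-ol (numbering of F8, C10 epimers) | ClC/C(C)=C/C[C@@H](C(C)=C)CC/C(C)=C/C(O)C/C(C)=C/CS(=O)(=O)c1ccccc1
F10 | step 15 | (1S)-6-(phenylsulfonyl)cembra-3E,7E,11E,15-tetraen-10-ol (C6 and C10 epimers) | C=C(C)[C@@H]1C/C=C(\C)CC(S(=O)(=O)c2ccccc2)/C=C(\C)CC(O)/C=C(\C)CC1
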